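**Retrosynthetic overview**
1. Target 34 ⇐ C9 acetylation, PMB removal, C3 angeloylation and hydroxyl-directed 4,5-epoxidation of the macrocyclic (3S,4Z)-allylic alcohol 30.
2. Ten-membered carbocycle ⇐ intramolecular Nozaki–Hiyama–Kishi closure of C3–C4 in iodo-aldehyde 27, then oxidation and CBS reduction to fix C3.
3. Key C7–C8 bond ⇐ intermolecular allylboration of the α-alkoxy epoxy-aldehyde 19 (C1–C3, C8–C10, C14) with the (Z)-allylboronate 6 (C5–C7, C11–C13); this sets C7 and C8 from C9.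
4. 19 ⇐ (S)-glycerate acetonide 10 by Z-selective Wittig reaction and VO(acac)2-directed epoxidation; 6 ⇐ silyloxypropanal 2 by Z-iodo-olefination and boron homologation.
5. Ring order: 1,10-oxirane (step 12) → carbocycle (step 21) → 4,5-oxirane (step 24).

Assumption: the stereodescriptors in the SMILES are taken at face value, i.e. (1R,3S,4S,5S,7R,8S,9S,10R) in germacrane numbering (ring C1–C10, C14 on C10, C15 on C4, isopropenyl C11–C13 on C7), with both oxiranes cis (ring carbons cis, i.e. derived from Z olefins); this numbering is used for locants throughout.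

Abbreviations: TBS = tert-butyldimethylsilyl; TBDPS = tert-butyldiphenylsilyl; PMB = 4-methoxybenzyl; Bpin = 4,4,5,5-tetramethyl-1,3,2-dioxaborolan-2-yl; angelate = (2Z)-2-methylbut-2-enoate.

**Fragment 6 (allylboronate)**

Step 1
Reactants: 1 3-[(tert-butyldimethylsilyl)oxy]propan-1-ol
Product: 2 3-[(tert-butyldimethylsilyl)oxy]propanal
Conditions: TEMPO (0.1 equiv), PhI(OAc)2 (1.1 equiv), CH2Cl2, rt
Reagents that add atoms: none
Why: Oxoammonium (TEMPO)-catalysed oxidation of a primary alcohol stops at the aldehyde and leaves the silyl ether untouched.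

Step 2
Reactants: 2 3-[(tert-butyldimethylsilyl)oxy]propanal
Product: 3 (Z)-tert-butyl[(4-iodopent-3-en-1-yl)oxy]dimethylsilane
Conditions: EtPPh3I, n-BuLi, THF, 0 °C; I2, −78 °C; NaN(SiMe3)2, −20 °C; then 2, −78 °C → rt
Reagents that add atoms: ethyltriphenylphosphonium iodide (CC[P+](c1ccccc1)(c1ccccc1)c1ccccc1.[I-]); iodine ([I][I])
Why: Stork–Zhao-type Wittig olefination with the α-iodoethylidene ylide is kinetically controlled and gives the (Z)-2-iodoalk-2-ene with iodine cis to the chain.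

Step 3
Reactants: 3 (Z)-tert-butyl[(4-iodopent-3-en-1-yl)oxy]dimethylsilane
Product: 6 (Z)-tert-butyldimethyl{[4-methyl-5-(Bpin)pent-3-en-1-yl]oxy}silane, via alkenyllithium 4 (not isolated), via chloromethyl borate ate complex 5 (not isolated)
Conditions: t-BuLi (2.1 equiv), Et2O, −78 °C; then ClCH2Bpin, −78 °C → rt
Reagents that add atoms: 2-(chloromethyl)-4,4,5,5-tetramethyl-1,3,2-dioxaborolane (ClCB1OC(C)(C)C(C)(C)O1)
Why: Iodine–lithium exchange and the Matteson-type 1,2-metallate shift of the alkenyl group onto the chloromethyl carbon both retain olefin geometry, so the CH2B group ends up cis to the chain (Z-allylboronate).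

**Wittig salt 9**

Step 4
Reactants: 7 3-bromopropan-1-ol
Product: 8 (3-bromopropoxy)(tert-butyl)diphenylsilane
Conditions: TBDPSCl, imidazole, DMF, rt
Reagents that add atoms: tert-butylchlorodiphenylsilane (CC(C)(C)[Si](Cl)(c1ccccc1)c1ccccc1)
Why: Imidazole-promoted silylation of the primary alcohol gives a robust ether that survives every step until the late fluoride cleavage.

Step 5
Reactants: 8 (3-bromopropoxy)(tert-butyl)diphenylsilane
Product: 9 {3-[(tert-butyldiphenylsilyl)oxy]propyl}triphenylphosphonium bromide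
Conditions: PPh3, MeCN, reflux
Reagents that add atoms: triphenylphosphine (c1ccc(cc1)P(c1ccccc1)c1ccccc1)
Why: SN2 quaternisation of triphenylphosphine by the primary bromide gives the phosphonium salt.

**Fragment 19 (epoxy aldehyde)**

Step 6
Reactants: 10 methyl (4S)-2,2-dimethyl-1,3-dioxolane-4-carboxylate
Product: 11 (4S)-N-methoxy-N,2,2-trimethyl-1,3-dioxolane-4-carboxamide
Conditions: MeNH(OMe)·HCl, i-PrMgCl, THF, −20 °C
Reagents that add atoms: N,O-dimethylhydroxylamine hydrochloride (CNOC.Cl)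
Why: Weinreb amidation with the magnesium amide occurs at low temperature without epimerising the α-alkoxy centre that becomes C9.

Step 7
Reactants: 11 (4S)-N-methoxy-N,2,2-trimethyl-1,3-dioxolane-4-carboxamide
Product: 12 1-[(4S)-2,2-dimethyl-1,3-dioxolan-4-yl]ethan-1-one
Conditions: MeMgBr, THF, 0 °C
Reagents that add atoms: methylmagnesium bromide (C[Mg]Br)
Why: Weinreb ketone synthesis, in which the stable magnesium chelate prevents over-addition, delivers the methyl ketone (C10 and C14).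

Step 8
Reactants: 12 1-[(4S)-2,2-dimethyl-1,3-dioxolan-4-yl]ethan-1-one; 9 {3-[(tert-butyldiphenylsilyl)oxy]propyl}triphenylphosphonium bromide
Product: 14 (4R)-4-[(2Z)-5-(TBDPSO)pent-2-en-2-yl]-2,2-dimethyl-1,3-dioxolane, via phosphorus ylide 13 (not isolated)
Conditions: KN(SiMe3)2, THF, 0 °C; then 12, −78 °C → rt
Reagents that add atoms: none
Why: Wittig olefination of an α-alkoxy methyl ketone with a non-stabilised ylide is Z-selective (the oxygenated carbon ends up cis to the new chain), which fixes the later cis-oxirane geometry while the chiral-pool centre is untouched (its descriptor changes only through CIP priorities).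

Step 9
Reactants: 14 (4R)-4-[(2Z)-5-(TBDPSO)pent-2-en-2-yl]-2,2-dimethyl-1,3-dioxolane
Product: 15 (2R,3Z)-6-(TBDPSO)-3-methylhex-3-ene-1,2-diol
Conditions: AcOH/H2O 4:1, 40 °C
Reagents that add atoms: none
Why: Mild acid-catalysed acetal hydrolysis removes the isopropylidene group without touching the primary TBDPS ether or the olefin geometry.

Step 10
Reactants: 15 (2R,3Z)-6-(TBDPSO)-3-methylhex-3-ene-1,2-diol
Product: 16 (4R)-4-[(2Z)-5-(TBDPSO)pent-2-en-2-yl]-2-(4-methoxyphenyl)-1,3-dioxolane (acetal epimers)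
Conditions: 4-MeOC6H4CH(OMe)2, pyridinium p-toluenesulfonate (cat.), CH2Cl2, rt
Reagents that add atoms: 4-methoxybenzaldehyde dimethyl acetal (COC(OC)c1ccc(OC)cc1)
Why: Acid-catalysed transacetalisation ties the 1,2-diol into a 4-methoxybenzylidene acetal as the precursor of a regiodefined PMB ether.

Step 11
Reactants: 16 (4R)-4-[(2Z)-5-(TBDPSO)pent-2-en-2-yl]-2-(4-methoxyphenyl)-1,3-dioxolane
Product: 17 (2R,3Z)-6-(TBDPSO)-2-(PMBO)-3-methylhex-3-en-1-ol
Conditions: i-Bu2AlH, CH2Cl2, −78 → 0 °C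
Reagents that add atoms: none
Why: Reductive acetal opening, in which the aluminium hydride coordinates the less hindered primary oxygen and cleaves that C–O bond, leaves the PMB group on the secondary C9 oxygen and frees the primary C8 alcohol.

Step 12
Reactants: 17 (2R,3Z)-6-(TBDPSO)-2-(PMBO)-3-methylhex-3-en-1-ol
Product: 18 (2S)-2-[(2R,3R)-3-(2-(TBDPSO)ethyl)-2-methyloxiran-2-yl]-2-(PMBO)ethan-1-ol
Conditions: VO(acac)2 (5 mol %), t-BuOOH, CH2Cl2, rt
Reagents that add atoms: tert-butyl hydroperoxide (CC(C)(C)OO)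
Why: In this vanadium-catalysed homoallylic-alcohol-directed epoxidation, A(1,3) strain of the Z olefin holds the C9–H in the olefin plane, so the vanadate on the C8 oxygen delivers oxygen to the face carrying C8 (anti to OPMB), setting C1 and C10 (both R, erythro to C9) as the cis-oxirane.

Step 13
Reactants: 18 (2S)-2-[(2R,3R)-3-(2-(TBDPSO)ethyl)-2-methyloxiran-2-yl]-2-(PMBO)ethan-1-ol
Product: 19 (2R)-2-[(2R,3R)-3-(2-(TBDPSO)ethyl)-2-methyloxiran-2-yl]-2-(PMBO)acetaldehyde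
Conditions: Dess–Martin periodinane, pyridine, CH2Cl2, 0 °C → rt
Reagents that add atoms: none
Why: Buffered Dess–Martin oxidation gives the α-alkoxy aldehyde without epimerising C9 or opening the oxirane (the descriptor at C9 changes only through CIP priorities).

**Fragment union and endgame**

Step 14
Reactants: 6 (Z)-tert-butyldimethyl{[4-methyl-5-(Bpin)pent-3-en-1-yl]oxy}silane; 19 (2R)-2-[(2R,3R)-3-(2-(TBDPSO)ethyl)-2-methyloxiran-2-yl]-2-(PMBO)acetaldehyde
Product: 21 (1S,2S,3R)-1-[(2R,3R)-3-(2-(TBDPSO)ethyl)-2-methyloxiran-2-yl]-1-(PMBO)-3-[2-(TBSO)ethyl]-4-methylpent-4-en-2-ol, via pinacol borate ester 20 (not isolated)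
Conditions: toluene (1 M), 4 Å molecular sieves, rt → 40 °C, 48 h; aq. NaHCO3 work-up
Reagents that add atoms: none
Why: This intermolecular carbonyl allylation (allylboration) runs through a closed Zimmerman–Traxler chair in which the Z-allylboronate gives the C7/C8 syn pair and Cornforth/Felkin-type addition anti to the α-OPMB group gives the 8,9-anti pattern, so C7 (R) and C8 (S) are set from C9 and the isopropenyl group is created.

Step 15
Reactants: 21 (1S,2S,3R)-1-[(2R,3R)-3-(2-(TBDPSO)ethyl)-2-methyloxiran-2-yl]-1-(PMBO)-3-[2-(TBSO)ethyl]-4-methylpent-4-en-2-ol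
Product: 22 (1S,2S,3R)-1-[(2R,3R)-3-(2-(TBDPSO)ethyl)-2-methyloxiran-2-yl]-1-(PMBO)-3-[2-(TBSO)ethyl]-4-methylpent-4-en-2-yl (2Z)-2-methylbut-2-enoate
Conditions: angelic acid, 2,4,6-Cl3C6H2COCl, Et3N, toluene, rt; then 21, 75 °C
Reagents that add atoms: angelic acid (C/C=C(/C)C(=O)O)
Why: Yamaguchi-type mixed-anhydride esterification without a nucleophilic catalyst acylates the hindered C8 alcohol without angelate-to-tiglate isomerisation, and this ester also protects C8 to the end.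

Step 16
Reactants: 22 C8 angelate with C5-OTBS and C3-OTBDPS
Product: 23 (1S,2S,3R)-1-[(2R,3R)-3-(2-(TBDPSO)ethyl)-2-methyloxiran-2-yl]-1-(PMBO)-3-(2-hydroxyethyl)-4-methylpent-4-en-2-yl (2Z)-2-methylbut-2-enoate
Conditions: HF·pyridine, pyridine, THF, 0 °C
Reagents that add atoms: none
Why: Buffered fluoride desilylation removes the primary TBS ether far faster than the primary TBDPS ether and tolerates the oxirane and esters.

Step 17
Reactants: 23 C5 alcohol
Product: 24 (1S,2S,3R)-1-[(2R,3R)-3-(2-(TBDPSO)ethyl)-2-methyloxiran-2-yl]-1-(PMBO)-4-methyl-3-(2-oxoethyl)pent-4-en-2-yl (2Z)-2-methylbut-2-enoate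
Conditions: Dess–Martin periodinane, pyridine, CH2Cl2, 0 °C → rt
Reagents that add atoms: none
Why: Dess–Martin oxidation converts the primary C5 alcohol into the aldehyde under neutral conditions compatible with all other groups.

Step 18
Reactants: 24 C5 aldehyde
Product: 25 (1S,2S,3R)-1-[(2R,3R)-3-(2-(TBDPSO)ethyl)-2-methyloxiran-2-yl]-1-(PMBO)-3-[(2Z)-3-iodobut-2-en-1-yl]-4-methylpent-4-en-2-yl (2Z)-2-methylbut-2-enoate
Conditions: EtPPh3I, n-BuLi, THF, 0 °C; I2, −78 °C; NaN(SiMe3)2, −20 °C; then 24, −78 °C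
Reagents that add atoms: ethyltriphenylphosphonium iodide (CC[P+](c1ccccc1)(c1ccccc1)c1ccccc1.[I-]); iodine ([I][I])
Why: The Stork–Zhao-type Wittig olefination installs C4 and C15 as the (Z)-alkenyl iodide (iodine cis to C6), which fixes the 4Z geometry needed for the cis 4,5-oxirane.

Step 19
Reactants: 25 (Z)-alkenyl iodide with C3-OTBDPS
Product: 26 (1S,2S,3R)-1-[(2R,3R)-3-(2-hydroxyethyl)-2-methyloxiran-2-yl]-1-(PMBO)-3-[(2Z)-3-iodobut-2-en-1-yl]-4-methylpent-4-en-2-yl (2Z)-2-methylbut-2-enoate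
Conditions: Bu4NF, AcOH, THF, 0 °C → rt
Reagents that add atoms: none
Why: Acetic-acid-buffered fluoride desilylation frees the primary C3 alcohol without acyl migration, ester cleavage or base-induced oxirane opening.

Step 20
Reactants: 26 C3 alcohol
Product: 27 (1S,2S,3R)-1-[(2R,3R)-2-methyl-3-(2-oxoethyl)oxiran-2-yl]-1-(PMBO)-3-[(2Z)-3-iodobut-2-en-1-yl]-4-methylpent-4-en-2-yl (2Z)-2-methylbut-2-enoate
Conditions: Dess–Martin periodinane, pyridine, CH2Cl2, 0 °C; used crude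
Reagents that add atoms: none
Why: Buffered Dess–Martin oxidation gives the base-sensitive β,γ-epoxy aldehyde under conditions that avoid β-elimination.

Step 21
Reactants: 27 iodo-aldehyde
Product: 28 (1R,3RS,4Z,7R,8S,9S,10R)-1,10-epoxy-3-hydroxy-9-(PMBO)germacra-4,11-dien-8-yl (2Z)-2-methylbut-2-enoate
Conditions: CrCl2 (10 equiv), NiCl2 (0.1 equiv), DMSO, 0.003 M, rt
Reagents that add atoms: none
Why: In this intramolecular Nozaki–Hiyama–Kishi reaction the alkenylchromium forms with retention of the Z geometry and adds chemoselectively to the aldehyde at high dilution to close the ten-membered ring, the C3 epimers being converged in steps 22 and 23.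

Step 22
Reactants: 28 macrocyclic allylic alcohol (C3 epimers)
Product: 29 (1R,4Z,7R,8S,9S,10R)-1,10-epoxy-9-(PMBO)-3-oxogermacra-4,11-dien-8-yl (2Z)-2-methylbut-2-enoate
Conditions: Dess–Martin periodinane, pyridine, CH2Cl2, 0 °C; used crude
Reagents that add atoms: none
Why: Dess–Martin oxidation merges both C3 epimers into one enone under non-basic conditions that keep the Z enone and the β,γ-oxirane intact.

Step 23
Reactants: 29 macrocyclic enone
Product: 30 (1R,3S,4Z,7R,8S,9S,10R)-1,10-epoxy-3-hydroxy-9-(PMBO)germacra-4,11-dien-8-yl (2Z)-2-methylbut-2-enoate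
Conditions: (R)-2-methyl-CBS-oxazaborolidine (0.5 equiv), catecholborane (1.5 equiv), toluene/CH2Cl2, −78 °C
Reagents that add atoms: none
Why: Corey–Bakshi–Shibata reduction under reagent control, with the α-methylalkenyl arm as the large group, delivers hydride to give the (3S)-allylic alcohol by clean 1,2-reduction.

Step 24
Reactants: 30 (3S)-allylic alcohol
Product: 31 (1R,3S,4R,5S,7R,8S,9S,10R)-1,10:4,5-diepoxy-3-hydroxy-9-(PMBO)germacr-11-en-8-yl (2Z)-2-methylbut-2-enoate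
Conditions: mCPBA (1.1 equiv), NaHCO3, CH2Cl2, −20 → 0 °C
Reagents that add atoms: 3-chloroperoxybenzoic acid (OOC(=O)c1cccc(Cl)c1)
Why: Peracid (Prilezhaev) epoxidation of a Z allylic alcohol is threo-selective (the hydrogen-bonded acyclic model and the medium-ring trans preference agree), setting C4 and C5 with the oxirane trans to the C3 oxygen, while the isopropenyl and angelate olefins react far more slowly.

Step 25
Reactants: 31 diepoxy alcohol
Product: 32 (1R,3S,4S,5S,7R,8S,9S,10R)-1,10:4,5-diepoxy-9-(PMBO)germacr-11-ene-3,8-diyl bis[(2Z)-2-methylbut-2-enoate]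
Conditions: angelic acid, 2,4,6-Cl3C6H2COCl, Et3N, toluene, rt; then 31, 75 °C
Reagents that add atoms: angelic acid (C/C=C(/C)C(=O)O)
Why: The same Yamaguchi-type mixed-anhydride esterification installs the C3 angelate without double-bond isomerisation and without touching any stereocentre (the C4 descriptor changes only through CIP priorities).

Step 26
Reactants: 32 bis-angelate PMB ether
Product: 33 (1R,3S,4S,5S,7R,8S,9S,10S)-1,10:4,5-diepoxy-9-hydroxygermacr-11-ene-3,8-diyl bis[(2Z)-2-methylbut-2-enoate]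
Conditions: DDQ, CH2Cl2/pH 7 buffer, 0 °C
Reagents that add atoms: none
Why: Oxidative PMB cleavage by DDQ under buffered conditions frees only the C9 hydroxyl and tolerates oxiranes, esters and the isopropenyl group (the C10 descriptor changes only through CIP priorities).

Step 27
Reactants: 33 C9 alcohol
Product: 34 (1R,3S,4S,5S,7R,8S,9S,10R)-9-acetoxy-1,10:4,5-diepoxygermacr-11-ene-3,8-diyl bis[(2Z)-2-methylbut-2-enoate] (CNP0220329.1)
Conditions: Ac2O, pyridine, DMAP (cat.), CH2Cl2, 0 °C → rt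
Reagents that add atoms: acetic anhydride (CC(=O)OC(C)=O)
Why: Fast nucleophile-catalysed acetylation of the remaining secondary alcohol outruns any angelate migration and gives the target.

**Compound list**

1 | 3-[(tert-butyldimethylsilyl)oxy]propan-1-ol | OCCCO[Si](C)(C)C(C)(C)C | starting material
2 | 3-[(tert-butyldimethylsilyl)oxy]propanal | O=CCCO[Si](C)(C)C(C)(C)C | intermediate
3 | (Z)-tert-butyl[(4-iodopent-3-en-1-yl)oxy]dimethylsilane | C/C(I)=C/CCO[Si](C)(C)C(C)(C)C | intermediate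
4 | (E)-{5-[(tert-butyldimethylsilyl)oxy]pent-2-en-2-yl}lithium (lithium cis to the chain) | C/C([Li])=C/CCO[Si](C)(C)C(C)(C)C | intermediate (not isolated)
5 | lithium (chloromethyl){(E)-5-[(tert-butyldimethylsilyl)oxy]pent-2-en-2-yl}(pinacolato)borate | [Li+].C/C(=C/CCO[Si](C)(C)C(C)(C)C)[B-]1(CCl)OC(C)(C)C(C)(C)O1 | intermediate (not isolated)
6 | (Z)-tert-butyldimethyl{[4-methyl-5-(4,4,5,5-tetramethyl-1,3,2-dioxaborolan-2-yl)pent-3-en-1-yl]oxy}silane | C/C(CB1OC(C)(C)C(C)(C)O1)=C/CCO[Si](C)(C)C(C)(C)C | intermediate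
7 | 3-bromopropan-1-ol | OCCCBr | starting material
8 | (3-bromopropoxy)(tert-butyl)diphenylsilane | BrCCCO[Si](c1ccccc1)(c1ccccc1)C(C)(C)C | intermediate
9 | {3-[(tert-butyldiphenylsilyl)oxy]propyl}triphenylphosphonium bromide | CC(C)(C)[Si](c1ccccc1)(c1ccccc1)OCCC[P+](c1ccccc1)(c1ccccc1)c1ccccc1.[Br-] | intermediate
10 | methyl (4S)-2,2-dimethyl-1,3-dioxolane-4-carboxylate | COC(=O)[C@@H]1COC(C)(C)O1 | starting material
11 | (4S)-N-methoxy-N,2,2-trimethyl-1,3-dioxolane-4-carboxamide | CON(C)C(=O)[C@@H]1COC(C)(C)O1 | intermediate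
12 | 1-[(4S)-2,2-dimethyl-1,3-dioxolan-4-yl]ethan-1-one | CC(=O)[C@@H]1COC(C)(C)O1 | intermediate
13 | {3-[(tert-butyldiphenylsilyl)oxy]propylidene}triphenylphosphorane | CC(C)(C)[Si](c1ccccc1)(c1ccccc1)OCCC=P(c1ccccc1)(c1ccccc1)c1ccccc1 | intermediate (not isolated)
14 | (4R)-4-[(2Z)-5-{[tert-butyl(diphenyl)silyl]oxy}pent-2-en-2-yl]-2,2-dimethyl-1,3-dioxolane | C/C(=C/CCO[Si](c1ccccc1)(c1ccccc1)C(C)(C)C)[C@@H]1COC(C)(C)O1 | intermediate
15 | (2R,3Z)-6-{[tert-butyl(diphenyl)silyl]oxy}-3-methylhex-3-ene-1,2-diol | OC[C@H](O)/C(C)=C\CCO[Si](c1ccccc1)(c1ccccc1)C(C)(C)C | intermediate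
16 | (4R)-4-[(2Z)-5-{[tert-butyl(diphenyl)silyl]oxy}pent-2-en-2-yl]-2-(4-methoxyphenyl)-1,3-dioxolane (acetal epimers) | COc1ccc(cc1)C2OC[C@H](O2)/C(C)=C\CCO[Si](c3ccccc3)(c3ccccc3)C(C)(C)C | intermediate
17 | (2R,3Z)-6-{[tert-butyl(diphenyl)silyl]oxy}-2-[(4-methoxybenzyl)oxy]-3-methylhex-3-en-1-ol | OC[C@H](OCc1ccc(OC)cc1)/C(C)=C\CCO[Si](c1ccccc1)(c1ccccc1)C(C)(C)C | intermediate
18 | (2S)-2-[(2R,3R)-3-(2-{[tert-butyl(diphenyl)silyl]oxy}ethyl)-2-methyloxiran-2-yl]-2-[(4-methoxybenzyl)oxy]ethan-1-ol | CC(C)(C)[Si](c1ccccc1)(c1ccccc1)OCC[C@H]2O[C@@]2(C)[C@@H](OCc3ccc(OC)cc3)CO | intermediate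
19 | (2R)-2-[(2R,3R)-3-(2-{[tert-butyl(diphenyl)silyl]oxy}ethyl)-2-methyloxiran-2-yl]-2-[(4-methoxybenzyl)oxy]acetaldehyde | CC(C)(C)[Si](c1ccccc1)(c1ccccc1)OCC[C@H]2O[C@@]2(C)[C@@H](OCc3ccc(OC)cc3)C=O | intermediate
20 | pinacol borate ester of alcohol 21 (O–Bpin on C8) | CC(C)(C)[Si](c1ccccc1)(c1ccccc1)OCC[C@H]2O[C@@]2(C)[C@@H](OCc3ccc(OC)cc3)[C@@H](OB4OC(C)(C)C(C)(C)O4)[C@@H](C(C)=C)CCO[Si](C)(C)C(C)(C)C | intermediate (not isolated)
21 | (1S,2S,3R)-1-[(2R,3R)-3-(2-(TBDPSO)ethyl)-2-methyloxiran-2-yl]-1-(PMBO)-3-[2-(TBSO)ethyl]-4-methylpent-4-en-2-ol (germacrane 1R,7R,8S,9S,10R) | CC(C)(C)[Si](c1ccccc1)(c1ccccc1)OCC[C@H]2O[C@@]2(C)[C@@H](OCc3ccc(OC)cc3)[C@@H](O)[C@@H](C(C)=C)CCO[Si](C)(C)C(C)(C)C | intermediate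
22 | C8 angelate of 21 | CC(C)(C)[Si](c1ccccc1)(c1ccccc1)OCC[C@H]2O[C@@]2(C)[C@@H](OCc3ccc(OC)cc3)[C@@H](OC(=O)/C(C)=C\C)[C@@H](C(C)=C)CCO[Si](C)(C)C(C)(C)C | intermediate
23 | C5 alcohol (3-(2-hydroxyethyl) analogue of 22) | CC(C)(C)[Si](c1ccccc1)(c1ccccc1)OCC[C@H]2O[C@@]2(C)[C@@H](OCc3ccc(OC)cc3)[C@@H](OC(=O)/C(C)=C\C)[C@@H](C(C)=C)CCO | intermediate
24 | C5 aldehyde (3-(2-oxoethyl) analogue) | CC(C)(C)[Si](c1ccccc1)(c1ccccc1)OCC[C@H]2O[C@@]2(C)[C@@H](OCc3ccc(OC)cc3)[C@@H](OC(=O)/C(C)=C\C)[C@@H](C(C)=C)CC=O | intermediate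
25 | (Z)-alkenyl iodide (3-[(2Z)-3-iodobut-2-en-1-yl] analogue) with C3-OTBDPS | CC(C)(C)[Si](c1ccccc1)(c1ccccc1)OCC[C@H]2O[C@@]2(C)[C@@H](OCc3ccc(OC)cc3)[C@@H](OC(=O)/C(C)=C\C)[C@@H](C(C)=C)C/C=C(/C)I | intermediate
26 | C3 alcohol of the (Z)-alkenyl iodide | OCC[C@H]2O[C@@]2(C)[C@@H](OCc3ccc(OC)cc3)[C@@H](OC(=O)/C(C)=C\C)[C@@H](C(C)=C)C/C=C(/C)I | intermediate
27 | C3 aldehyde of the (Z)-alkenyl iodide (iodo-aldehyde) | O=CC[C@H]2O[C@@]2(C)[C@@H](OCc3ccc(OC)cc3)[C@@H](OC(=O)/C(C)=C\C)[C@@H](C(C)=C)C/C=C(/C)I | intermediate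
28 | (1R,3RS,4Z,7R,8S,9S,10R)-1,10-epoxy-3-hydroxy-9-[(4-methoxybenzyl)oxy]germacra-4,11-dien-8-yl (2Z)-2-methylbut-2-enoate | C=C(C)[C@H]1C/C=C(/C)C(O)C[C@H]2O[C@@]2(C)[C@@H](OCc3ccc(OC)cc3)[C@H]1OC(=O)/C(C)=C\C | intermediate
29 | (1R,4Z,7R,8S,9S,10R)-1,10-epoxy-9-[(4-methoxybenzyl)oxy]-3-oxogermacra-4,11-dien-8-yl (2Z)-2-methylbut-2-enoate | C=C(C)[C@H]1C/C=C(/C)C(=O)C[C@H]2O[C@@]2(C)[C@@H](OCc3ccc(OC)cc3)[C@H]1OC(=O)/C(C)=C\C | intermediate
30 | (1R,3S,4Z,7R,8S,9S,10R)-1,10-epoxy-3-hydroxy-9-[(4-methoxybenzyl)oxy]germacra-4,11-dien-8-yl (2Z)-2-methylbut-2-enoate | C=C(C)[C@H]1C/C=C(/C)[C@@H](O)C[C@H]2O[C@@]2(C)[C@@H](OCc3ccc(OC)cc3)[C@H]1OC(=O)/C(C)=C\C | intermediate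
31 | (1R,3S,4R,5S,7R,8S,9S,10R)-1,10:4,5-diepoxy-3-hydroxy-9-[(4-methoxybenzyl)oxy]germacr-11-en-8-yl (2Z)-2-methylbut-2-enoate | C=C(C)[C@H]1C[C@@H]2O[C@]2(C)[C@@H](O)C[C@H]2O[C@@]2(C)[C@@H](OCc3ccc(OC)cc3)[C@H]1OC(=O)/C(C)=C\C | intermediate
32 | (1R,3S,4S,5S,7R,8S,9S,10R)-1,10:4,5-diepoxy-9-[(4-methoxybenzyl)oxy]germacr-11-ene-3,8-diyl bis[(2Z)-2-methylbut-2-enoate] | C=C(C)[C@H]1C[C@@H]2O[C@]2(C)[C@@H](OC(=O)/C(C)=C\C)C[C@H]2O[C@@]2(C)[C@@H](OCc3ccc(OC)cc3)[C@H]1OC(=O)/C(C)=C\C | intermediate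
33 | (1R,3S,4S,5S,7R,8S,9S,10S)-1,10:4,5-diepoxy-9-hydroxygermacr-11-ene-3,8-diyl bis[(2Z)-2-methylbut-2-enoate] | C=C(C)[C@H]1C[C@@H]2O[C@]2(C)[C@@H](OC(=O)/C(C)=C\C)C[C@H]2O[C@@]2(C)[C@@H](O)[C@H]1OC(=O)/C(C)=C\C | intermediate
34 | (1R,3S,4S,5S,7R,8S,9S,10R)-9-acetoxy-1,10:4,5-diepoxygermacr-11-ene-3,8-diyl bis[(2Z)-2-methylbut-2-enoate] (CNP0220329.1) | C=C(C)[C@H]1C[C@@H]2O[C@]2(C)[C@@H](OC(=O)/C(C)=C\C)C[C@H]2O[C@@]2(C)[C@@H](OC(C)=O)[C@H]1OC(=O)/C(C)=C\C | target

**Totals**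

Total step count: 27 (3 for fragment 6, 2 for salt 9, 8 for fragment 19, 14 from the coupling onward).
Longest linear sequence: 22 steps (10 → 34, steps 6–27; the branch from 7 is equally long).

**Steps most likely to fail, with fallbacks**

Step 21 (ring closure). The β,γ-epoxy aldehyde 27 is labile, and a ten-membered closure competes with proto-deiodination and oligomerisation. Fallback: close the same C4=C5 region by olefin metathesis instead of a carbonyl addition. Setting out from aldehyde 24, Wittig methylenation (Ph3P=CH2, THF, −78 °C) gives the C5-vinyl silyl ether F1. Bu4NF/AcOH then gives the C5-vinyl C3-alcohol F2, and Dess–Martin oxidation gives the C5-vinyl C3-aldehyde F3. Addition of isopropenylmagnesium bromide (CH2=C(CH3)MgBr, THF, −78 °C) gives the C3-isopropenyl carbinol F4 as a C3 epimer mixture. Ring-closing metathesis with the second-generation Hoveyda–Grubbs catalyst (toluene, 80 °C, 1 mM) joins C4 and C5 with loss of ethene; the ten-membered ring accommodates only the Z olefin. This comes back to the route at 28.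

Step 22 (oxidation to the enone). Ketone 29 has an acidic C2–H between the carbonyl and the 1,10-oxirane and can open to a γ-hydroxy dienone by E1cB elimination before it is reduced. Fallback: avoid the ketone and correct C3 by substitution instead of redox. Setting out from 28, the C3 epimers are separated; the (3S) epimer is 30 itself. The (3R) epimer is inverted by a Mitsunobu reaction (4-nitrobenzoic acid, PPh3, DIAD, toluene, 0 °C) to the (3S)-4-nitrobenzoate F5. Its activated ester is cleaved selectively (K2CO3, MeOH, 0 °C) in the presence of the hindered angelate, coming back to the route at 30.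

Step 24 (4,5-epoxidation). Facial selectivity in the ten-membered ring rests on conformational models, and the free C3 hydroxyl could also attack the 1,10-oxirane transannularly under the acidic by-product. Fallback: use steric rather than hydrogen-bond control and reverse the order of events. Setting out from 30, angeloylation under the conditions of step 25 gives the bis-angelate diene F6. Epoxidation with dimethyldioxirane (acetone, −20 °C) then occurs on the open face anti to the bulky C3 ester, coming back to the route at 32.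

**Further compounds**

F1 | step 21 | C5-vinyl silyl ether (24 with CH=CH2 in place of CH=O) | CC(C)(C)[Si](c1ccccc1)(c1ccccc1)OCC[C@H]2O[C@@]2(C)[C@@H](OCc3ccc(OC)cc3)[C@@H](OC(=O)/C(C)=C\C)[C@@H](C(C)=C)CC=C
F2 | step 21 | C5-vinyl C3-alcohol | OCC[C@H]2O[C@@]2(C)[C@@H](OCc3ccc(OC)cc3)[C@@H](OC(=O)/C(C)=C\C)[C@@H](C(C)=C)CC=C
F3 | step 21 | C5-vinyl C3-aldehyde | O=CC[C@H]2O[C@@]2(C)[C@@H](OCc3ccc(OC)cc3)[C@@H](OC(=O)/C(C)=C\C)[C@@H](C(C)=C)CC=C
F4 | step 21 | C3-isopropenyl carbinol (C3 epimers) | C=C(C)C(O)C[C@H]2O[C@@]2(C)[C@@H](OCc3ccc(OC)cc3)[C@@H](OC(=O)/C(C)=C\C)[C@@H](C(C)=C)CC=C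
F5 | step 22 | (3S)-4-nitrobenzoate of 30 | C=C(C)[C@H]1C/C=C(/C)[C@@H](OC(=O)c2ccc(cc2)[N+](=O)[O-])C[C@H]2O[C@@]2(C)[C@@H](OCc3ccc(OC)cc3)[C@H]1OC(=O)/C(C)=C\C
F6 | step 24 | bis-angelate diene (C3 angelate of 30) | C=C(C)[C@H]1C/C=C(/C)[C@@H](OC(=O)/C(C)=C\C)C[C@H]2O[C@@]2(C)[C@@H](OCc3ccc(OC)cc3)[C@H]1OC(=O)/C(C)=C\C
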